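The synthesis rests on cutting the palmitoyl chain between C5' and C6', an unactivated CH2–CH2 bond four methylenes from ester carbonyl C1'. This spacing is the feature exploited. C1'–C5' is adipic acid minus CO2 and C6'–C16' is lauric acid minus CO2, so two like-polarised carbons can be united as radicals by mixed Kolbe electrolysis. The precursor is the hydrogen adipate of the C10 carbinol on the finished oxolane core (ring O/C6–C9, 7-O-TES, C18=C19 intact; nonadecene numbering). One operation expels two CO2, completes the C16 ester and, on acidifying the methanolic electrolyte, frees the C7 hydroxyl. The core arises by chloroaldehyde aldol, syn reduction and chloride displacement.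

Key step: step 9

Assumption: (2S,5S)-2,5-diphenylpyrrolidine is taken to deliver the (R)-chloroaldehyde (steric shielding model). Both catalyst antipodes are commercial, so a reversed sense of induction would only swap the catalyst.

Step 1
Reactants: 1 heptanal
Product: 2 (2R)-2-chloroheptanal
Conditions: NCS, (2S,5S)-2,5-diphenylpyrrolidine (10 mol %), CH2Cl2, 0 °C to rt; pentane, filtration; used without chromatography
Reagents that add atoms: N-chlorosuccinimide O=C1CCC(=O)N1Cl
Why: Enamine-catalysed asymmetric α-chlorination of an unbranched aldehyde, in which the C2-symmetric amine shields one enamine face and sets C6 as R, the configuration that later inverts to S.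

Step 2
Reactants: 2 (2R)-2-chloroheptanal, 3 (E)-4-phenylbut-3-en-2-one
Product: 5 (1E,5S,6R)-6-chloro-5-hydroxy-1-phenylundec-1-en-3-one, via lithium dienolate 4 (not isolated)
Conditions: LDA, THF, −78 °C, 3; then 2, −78 °C; aq NH4Cl at −78 °C
Reagents that add atoms: lithium diisopropylamide [Li]N(C(C)C)C(C)C (lithium, held only by 4)
Why: Kinetic lithium enolate aldol addition to an α-chloroaldehyde, in which the Cornforth/polar Felkin–Anh transition state should give the 1,2-anti chlorohydrin, so that C6 sets C7 as S.

Step 3
Reactants: 5 (1E,5S,6R)-6-chloro-5-hydroxy-1-phenylundec-1-en-3-one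
Product: 7 (1E,3R,5S,6R)-6-chloro-1-phenylundec-1-ene-3,5-diol, via diethylboryl chelate 6 (not isolated)
Conditions: Et2BOMe, THF/MeOH, −78 °C; NaBH4; AcOH, then MeOH co-evaporation
Reagents that add atoms: diethyl(methoxy)borane CCB(CC)OC (boron and ethyl groups, held only by 6)
Why: Narasaka–Prasad reduction, in which external hydride attacks the six-membered boron chelate axially, so that C7 controls C9 and the 1,3-syn diol (9R) should form by clean 1,2-reduction of the enone.

Step 4
Reactants: 7 (1E,3R,5S,6R)-6-chloro-1-phenylundec-1-ene-3,5-diol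
Product: 8 (2S,3S,5R)-2-pentyl-5-[(E)-2-phenylethenyl]oxolan-3-ol
Conditions: AgOTf, Ag2O, THF, rt to 50 °C, dark
Reagents that add atoms: none
Why: Silver(I)-assisted intramolecular SN2 etherification (5-exo-tet), in which the C9 hydroxyl displaces chloride with inversion (6R to 6S) to give the 2,3-cis-2,5-trans oxolane, while the non-basic medium holds back epoxide formation from the C7 hydroxyl.

Step 5
Reactants: 8 (2S,3S,5R)-2-pentyl-5-[(E)-2-phenylethenyl]oxolan-3-ol
Product: 9 triethyl{[(2S,3S,5R)-2-pentyl-5-[(E)-2-phenylethenyl]oxolan-3-yl]oxy}silane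
Conditions: TESCl, imidazole, CH2Cl2, 0 °C to rt
Reagents that add atoms: chlorotriethylsilane CC[Si](Cl)(CC)CC
Why: Standard silylation of the only hydroxyl present, which marks O7 before O10 exists and so settles which oxygen is acylated later.

Step 6
Reactants: 9 triethyl{[(2S,3S,5R)-2-pentyl-5-[(E)-2-phenylethenyl]oxolan-3-yl]oxy}silane
Product: 11 (2R,4S,5S)-5-pentyl-4-(triethylsilyloxy)oxolane-2-carbaldehyde, via secondary ozonide 10 (not isolated)
Conditions: O3, CH2Cl2, −78 °C; PPh3, −78 °C to rt
Reagents that add atoms: ozone [O-][O+]=O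
Why: Ozonolysis with reductive work-up cleaves the only alkene present to the α-alkoxy aldehyde under neutral conditions that leave C9 and the silyl ether untouched.

Step 7
Reactants: 11 (2R,4S,5S)-5-pentyl-4-(triethylsilyloxy)oxolane-2-carbaldehyde, 12 9-bromonon-1-ene
Product: 14 (1R)-1-[(2R,4S,5S)-5-pentyl-4-(triethylsilyloxy)oxolan-2-yl]dec-9-en-1-ol, via non-8-enylmagnesium bromide 13 (not isolated)
Conditions: 12, Mg, Et2O, reflux; then 11, MgBr2·OEt2, CH2Cl2, −78 °C; aq NH4Cl
Reagents that add atoms: magnesium [Mg] (held only by 13)
Why: Chelation-controlled (Cram chelate) Grignard addition, in which magnesium bridges the aldehyde oxygen and the ring oxygen and the nucleophile enters from the side of the C9 hydrogen, which should set C10 as R (threo to C9).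

Step 8
Reactants: 14 (1R)-1-[(2R,4S,5S)-5-pentyl-4-(triethylsilyloxy)oxolan-2-yl]dec-9-en-1-ol, 15 adipic acid
Product: 16 6-{[(1R)-1-[(2R,4S,5S)-5-pentyl-4-(triethylsilyloxy)oxolan-2-yl]dec-9-en-1-yl]oxy}-6-oxohexanoic acid
Conditions: 15 (5 equiv), EDC·HCl, DMAP, THF/CH2Cl2, rt; aqueous wash
Reagents that add atoms: none
Why: Steglich esterification of the only free hydroxyl, with the symmetrical diacid in fivefold excess so that statistics favour the monoester and the surplus acid is washed out with water.

Step 9
Reactants: 16 6-{[(1R)-1-[(2R,4S,5S)-5-pentyl-4-(triethylsilyloxy)oxolan-2-yl]dec-9-en-1-yl]oxy}-6-oxohexanoic acid, 17 dodecanoic (lauric) acid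
Product: 19 (1R)-1-[(2R,4S,5S)-4-hydroxy-5-pentyloxolan-2-yl]dec-9-en-1-yl hexadecanoate, via TES-protected palmitate 18 (not isolated)
Conditions: 17 (8 equiv), NaOMe (5 mol % of total acid), MeOH, Pt anode/steel cathode, undivided cell, ca. 200 mA cm−2, 40–45 °C, stopped while still acidic; then HCl/MeOH (to ca. 0.1 M), 0 °C to rt
Reagents that add atoms: none
Why: Mixed Kolbe electrolysis: both carboxylates are oxidised by one electron at the platinum anode, lose CO2 and give the primary 4-(alkoxycarbonyl)butyl and undecyl radicals, which combine at the electrode surface to form C5'–C6'. The closest known reaction type is the cross-Kolbe chain extension of alkyl hydrogen adipates with fatty acids. No ring is closed and no stereocentre is created, and C6, C7, C9 and C10 lie six or more bonds from the radical centre and stay untouched. The step needs hetero- over homo-coupling, secured by the large excess of cheap 17 so that the radical from 16 meets mostly undecyl radicals, and it needs coupling over further oxidation to a cation, secured because both acids are unbranched and carry no α-heteroatom. The C18=C19 alkene should be spared because the adsorbed carboxylate layer shields the anode, intramolecular radical addition would need a ring of 15 or more members, and a steel cathode avoids hydrogenation. Acidifying the methanolic electrolyte then methanolyses the TES ether far faster than the secondary palmitate, any silyl loss already in the cell converges on the same product, and the trans relation of O7 and the C9 side chain blocks acyl migration.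

Compound list
1 | heptanal | CCCCCCC=O | starting material
2 | (2R)-2-chloroheptanal | O=C[C@H](Cl)CCCCC | intermediate
3 | (E)-4-phenylbut-3-en-2-one | CC(=O)/C=C/c1ccccc1 | starting material
4 | lithium dienolate of 3 | [Li+].[O-]C(=C)/C=C/c1ccccc1 | intermediate
5 | (1E,5S,6R)-6-chloro-5-hydroxy-1-phenylundec-1-en-3-one | O=C(/C=C/c1ccccc1)C[C@H](O)[C@H](Cl)CCCCC | intermediate
6 | O-diethylboryl chelate of 5 | O=C(/C=C/c1ccccc1)C[C@H](OB(CC)CC)[C@H](Cl)CCCCC | intermediate
7 | (1E,3R,5S,6R)-6-chloro-1-phenylundec-1-ene-3,5-diol | c1ccccc1/C=C/[C@H](O)C[C@H](O)[C@H](Cl)CCCCC | intermediate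
8 | (2S,3S,5R)-2-pentyl-5-[(E)-2-phenylethenyl]oxolan-3-ol | c1ccccc1/C=C/[C@H]2C[C@H](O)[C@H](CCCCC)O2 | intermediate
9 | triethylsilyl ether of 8 | c1ccccc1/C=C/[C@H]2C[C@H](O[Si](CC)(CC)CC)[C@H](CCCCC)O2 | intermediate
10 | secondary ozonide of 9 (3-phenyl-5-oxolanyl-1,2,4-trioxolane, new centres undefined) | c1ccccc1C2OOC(O2)[C@H]3C[C@H](O[Si](CC)(CC)CC)[C@H](CCCCC)O3 | intermediate
11 | (2R,4S,5S)-5-pentyl-4-(triethylsilyloxy)oxolane-2-carbaldehyde | O=C[C@H]1C[C@H](O[Si](CC)(CC)CC)[C@H](CCCCC)O1 | intermediate
12 | 9-bromonon-1-ene | C=CCCCCCCCBr | starting material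
13 | non-8-enylmagnesium bromide | C=CCCCCCCC[Mg]Br | intermediate
14 | (1R)-1-[(2R,4S,5S)-5-pentyl-4-(triethylsilyloxy)oxolan-2-yl]dec-9-en-1-ol | C=CCCCCCCC[C@@H](O)[C@H]1C[C@H](O[Si](CC)(CC)CC)[C@H](CCCCC)O1 | intermediate
15 | adipic acid | OC(=O)CCCCC(=O)O | starting material
16 | hydrogen adipate of 14 | C=CCCCCCCC[C@@H](OC(=O)CCCCC(=O)O)[C@H]1C[C@H](O[Si](CC)(CC)CC)[C@H](CCCCC)O1 | intermediate
17 | dodecanoic (lauric) acid | CCCCCCCCCCCC(=O)O | starting material
18 | (1R)-1-[(2R,4S,5S)-5-pentyl-4-(triethylsilyloxy)oxolan-2-yl]dec-9-en-1-yl hexadecanoate | C=CCCCCCCC[C@@H](OC(=O)CCCCCCCCCCCCCCC)[C@H]1C[C@H](O[Si](CC)(CC)CC)[C@H](CCCCC)O1 | intermediate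
19 | (1R)-1-[(2R,4S,5S)-4-hydroxy-5-pentyloxolan-2-yl]dec-9-en-1-yl hexadecanoate | C=CCCCCCCC[C@@H](OC(=O)CCCCCCCCCCCCCCC)[C@H]1C[C@H](O)[C@H](CCCCC)O1 | target

Total step count: 9. Longest linear sequence: 9 steps (1 to 19). All other inputs (3, 12, 15, 17) are commercial.

Steps most likely to fail

Step 9. Radical pairing may run too far toward symmetrical coupling. The ester-bearing radical may be oxidised further to a cation and trapped by methanol. Precipitating hydrocarbon may foul the anode. The fallback keeps the same bond but replaces radical–radical pairing by a metal-mediated radical capture. It sets out from 16, which with N-hydroxyphthalimide, DIC and DMAP in CH2Cl2 should give the N-(acyloxy)phthalimide ester F1. Nickel-catalysed decarboxylative alkyl–alkyl coupling follows (NiCl2·glyme, 4,4'-di-tert-butyl-2,2'-bipyridine, THF/DMF, rt), using diundecylzinc F2 made from commercial undecylmagnesium bromide and ZnCl2. This comes back to the route at 18, and the closing acid methanolysis of step 9 then gives 19.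

Step 7. Incomplete chelation may lead to poor facial selectivity at the aldehyde, and the basic reagent may enolise the α-alkoxy aldehyde. The fallback sets C10 by hydride delivery instead of carbon delivery. It sets out from stereochemically impure 14, which Dess–Martin oxidation (CH2Cl2, NaHCO3) should convert into the oxolanyl ketone F3. L-Selectride in THF at −78 °C under Felkin–Anh control (hydride anti to the ring C–O bond) should then return the threo carbinol, so the route is rejoined at 14.

Step 2. The lithium base and aldolate may racemise the chloroaldehyde. The aldolate may close onto the chloride in a Darzens-type process on warming. The anti selectivity may also erode. The fallback removes all strong base from the C7–C8 bond formation. It sets out from 3, which with TMSOTf and Et3N in CH2Cl2 should give the 2-(trimethylsilyloxy)diene F4. A BF3·OEt2-mediated Mukaiyama aldol addition of F4 to 2 in CH2Cl2 at −78 °C (open, polar Felkin–Anh transition state) and mild acidic work-up comes back to the route at 5.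

Further compounds
F1 | step 9 | N-(acyloxy)phthalimide ester of 16 | C=CCCCCCCC[C@@H](OC(=O)CCCCC(=O)ON2C(=O)c3ccccc3C2=O)[C@H]1C[C@H](O[Si](CC)(CC)CC)[C@H](CCCCC)O1
F2 | step 9 | diundecylzinc | CCCCCCCCCCC[Zn]CCCCCCCCCCC
F3 | step 7 | 1-[(2R,4S,5S)-5-pentyl-4-(triethylsilyloxy)oxolan-2-yl]dec-9-en-1-one | C=CCCCCCCCC(=O)[C@H]1C[C@H](O[Si](CC)(CC)CC)[C@H](CCCCC)O1
F4 | step 2 | trimethyl{[(3E)-4-phenylbuta-1,3-dien-2-yl]oxy}silane | C=C(O[Si](C)(C)C)/C=C/c1ccccc1
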